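The depside is cut at the ester C–O bond between O-4 of ring B and the ring A carboxyl carbon, and ring A is unfolded at C1'–C6'. Ring A (O at C2' and C4', methyl at C3' and C6') has the pattern of a tetraketide with one extra C-methyl group. Its carboxyl carbon is shielded by the C2' and C6' substituents, and delivering that carbon as a linear ketene before the ring exists removes the shielding. In one flask, dioxinone 6, which carries a 3,5-dioxohexan-2-yl chain at C6, loses acetone, phenol 12 adds to the acylketene, and an amine folds the chain into the resorcylate. Protection, 2'-O-methylation, hydrogenolysis and C5' chlorination follow.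

Key step: step 9

Remark on the chemistry: the target has no stereocentre. The side-chain methine of 4, 6, 13 and 14 is racemic and enolisable and becomes the sp2 carbon C3' in step 9. Primed locants refer to ring A (acyl ring), unprimed locants to ring B.

Step 1
Reactants: 1 2,2,6-trimethyl-4H-1,3-dioxin-4-one
Product: 2 6-ethyl-2,2-dimethyl-4H-1,3-dioxin-4-one
Conditions: LiN(iPr)2 (1.1 equiv), THF/DMPU, −78 °C; MeI, −78 to −20 °C
Reagents that add atoms: iodomethane, CI
Why: Deprotonation of the C6 methyl group and reaction with a small, reactive halide in a polar cosolvent should place the new carbon at the gamma position (vinylogous enolate alkylation of a dioxinone).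

Step 2
Reactants: 2 6-ethyl-2,2-dimethyl-4H-1,3-dioxin-4-one; 3 acetyl chloride
Product: 4 2,2-dimethyl-6-(3-oxobutan-2-yl)-4H-1,3-dioxin-4-one (racemic)
Conditions: 2 (2 equiv), LiN(SiMe3)2 (2 equiv), THF, −78 °C; 3 (1 equiv), −78 °C; aq. HCl quench; surplus 2 recovered
Reagents that add atoms: none
Why: Gamma-C-acylation of the deprotonated dioxinone by an acid chloride (vinylogous Claisen-type acylation) should work because the second equivalent of deprotonated 2 removes the acidic proton of 4 and so prevents a second acylation.

Step 3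
Reactants: 4 2,2-dimethyl-6-(3-oxobutan-2-yl)-4H-1,3-dioxin-4-one; 5 N-methoxy-N-methylacetamide
Product: 6 2,2-dimethyl-6-(3,5-dioxohexan-2-yl)-4H-1,3-dioxin-4-one (racemic, largely enolised)
Conditions: LiN(iPr)2 (2.3 equiv), THF, −78 to −40 °C; 5 (1.1 equiv), −78 to −10 °C; aq. HCl to pH 3 at 0 °C; rapid chromatography, used promptly
Reagents that add atoms: none
Why: After double deprotonation the terminal carbon, formed last and most basic, adds to the Weinreb amide, and the N-methoxy chelate holds the adduct until the acid quench, so over-addition is excluded (dianion Claisen-type acylation, Weinreb ketone synthesis).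

Step 4
Reactants: 7 atraric acid (methyl 2,4-dihydroxy-3,6-dimethylbenzoate)
Product: 8 methyl 5-formyl-2,4-dihydroxy-3,6-dimethylbenzoate
Conditions: Cl2CHOMe (1.5 equiv), TiCl4 (3 equiv), CH2Cl2, −10 to 0 °C; then aq. HCl
Reagents that add atoms: dichloromethyl methyl ether, COC(Cl)Cl; water, O
Why: Rieche formylation can only strike C5, the single free ring position, which is ortho to 4-OH and para to 2-OH.

Step 5
Reactants: 8 methyl 5-formyl-2,4-dihydroxy-3,6-dimethylbenzoate
Product: 9 methyl 2,4-dihydroxy-3,5,6-trimethylbenzoate
Conditions: Et3SiH (3 equiv), TFA/CH2Cl2, 0 °C to rt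
Reagents that add atoms: none
Why: Ionic hydrogenation takes the aldehyde to the methyl group by two hydride transfers, because the ortho and para hydroxyl groups stabilise the benzylic cation and no free ring position is left for Friedel–Crafts dimerisation.

Step 6
Reactants: 9 methyl 2,4-dihydroxy-3,5,6-trimethylbenzoate
Product: 10 methyl 4-(allyloxy)-2-hydroxy-3,5,6-trimethylbenzoate
Conditions: allyl bromide (1.05 equiv), K2CO3 (1.1 equiv), acetone, 50 °C
Reagents that add atoms: allyl bromide, C=CCBr
Why: Williamson etherification with one equivalent of halide should select the 4-OH, since the 2-OH is tied to the ester carbonyl by a hydrogen bond and is less acidic.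

Step 7
Reactants: 10 methyl 4-(allyloxy)-2-hydroxy-3,5,6-trimethylbenzoate
Product: 11 methyl 4-(allyloxy)-2-(benzyloxy)-3,5,6-trimethylbenzoate
Conditions: BnBr (1.5 equiv), K2CO3 (2 equiv), DMF, 60 °C
Reagents that add atoms: benzyl bromide, BrCc1ccccc1
Why: With the 4-O position blocked, Williamson benzylation in a dipolar aprotic solvent at higher temperature should break the chelate and alkylate the only remaining hydroxyl group.

Step 8
Reactants: 11 methyl 4-(allyloxy)-2-(benzyloxy)-3,5,6-trimethylbenzoate
Product: 12 methyl 2-(benzyloxy)-4-hydroxy-3,5,6-trimethylbenzoate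
Conditions: Pd(PPh3)4 (3 mol %), morpholine (5 equiv), THF, rt
Reagents that add atoms: none
Why: Zerovalent palladium ionises the aryl allyl ether to a pi-allyl complex that morpholine intercepts (Tsuji–Trost deallylation), and the benzyl ether and the methyl ester are inert to these conditions.

Step 9
Reactants: 6 2,2-dimethyl-6-(3,5-dioxohexan-2-yl)-4H-1,3-dioxin-4-one; 12 methyl 2-(benzyloxy)-4-hydroxy-3,5,6-trimethylbenzoate
Product: 15 methyl 2-(benzyloxy)-4-[(2,4-dihydroxy-3,6-dimethylbenzoyl)oxy]-3,5,6-trimethylbenzoate, via acylketene 13 (not isolated), via aryl triketo ester 14 (not isolated)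
Conditions: 12 (1.0 equiv, 0.5 M), 4 Å MS, PhMe, 110 °C, 6 (1.3 equiv) in PhMe added over 2 h; cool to rt, Et3N (2 equiv), 12 h; 1 M HCl wash
Reagents that add atoms: none
Why: Thermal retro-hetero-Diels–Alder cleavage of 6 expels acetone in the rate-limiting step and gives acylketene 13, and the in-plane pseudopericyclic addition of the O–H of 12 forms the depside C–O bond at an sp carbon that has no ortho neighbours yet, so the two methyl groups beside O-4 should matter little. The closest known reaction type is the dioxinone thermolysis, ketene trapping and aldol aromatisation sequence to resorcylate esters, together with the acetoacetylation of phenols and hindered alcohols by 2,2,6-trimethyl-1,3-dioxin-4-one. Et3N then enolises 14 at C1', the carbon between the ester and the C2' ketone, and this carbon attacks the terminal methyl ketone carbon C6' in a 6-(enolendo)-exo-trig aldol closure permitted by the Baldwin rules, after which E1cB loss of water and tautomerisation of the C2' and C4' carbonyl groups deliver aromatic ring A. No stereocentre is created and the labile methine of 6 ends as sp2 C3'. The step needs chemoselectivity for intermolecular capture and C1'–C6' closure over attack of the C4' enol oxygen on the ketene or on the aryl ester (2-pyrone formation) and over Claisen closure from C5' with loss of aryloxide; this is secured by the single free hydroxyl group of 12, by feeding 6 slowly into a hot concentrated solution of 12 so that 13 never accumulates, and by a weak non-nucleophilic amine in an aprotic medium.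

Step 10
Reactants: 15 methyl 2-(benzyloxy)-4-[(2,4-dihydroxy-3,6-dimethylbenzoyl)oxy]-3,5,6-trimethylbenzoate
Product: 16 methyl 2-(benzyloxy)-4-{[4-(benzyloxy)-2-hydroxy-3,6-dimethylbenzoyl]oxy}-3,5,6-trimethylbenzoate
Conditions: BnBr (1.05 equiv), K2CO3 (1.1 equiv), acetone, rt to 40 °C
Reagents that add atoms: benzyl bromide, BrCc1ccccc1
Why: Williamson benzylation with one equivalent of halide should take the free, more acidic 4'-OH, while the 2'-OH stays hydrogen-bonded to the depside carbonyl.

Step 11
Reactants: 16 methyl 2-(benzyloxy)-4-{[4-(benzyloxy)-2-hydroxy-3,6-dimethylbenzoyl]oxy}-3,5,6-trimethylbenzoate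
Product: 17 methyl 2-(benzyloxy)-4-{[4-(benzyloxy)-2-methoxy-3,6-dimethylbenzoyl]oxy}-3,5,6-trimethylbenzoate
Conditions: MeI (5 equiv), K2CO3 (3 equiv), DMF, 40 °C
Reagents that add atoms: iodomethane, CI
Why: The 2'-OH is the only hydroxyl group left, so Williamson methylation with excess iodide is unambiguous, and the depside ester, di-ortho-substituted on both sides, should resist carbonate.

Step 12
Reactants: 17 methyl 2-(benzyloxy)-4-{[4-(benzyloxy)-2-methoxy-3,6-dimethylbenzoyl]oxy}-3,5,6-trimethylbenzoate
Product: 18 methyl 2-hydroxy-4-[(4-hydroxy-2-methoxy-3,6-dimethylbenzoyl)oxy]-3,5,6-trimethylbenzoate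
Conditions: H2 (1 atm), 10% Pd/C, EtOAc, rt
Reagents that add atoms: none
Why: Catalytic hydrogenolysis removes both benzyl ethers at once under neutral conditions that leave both esters and the methyl ether untouched, and no halogen is yet present to be lost.

Step 13
Reactants: 18 methyl 2-hydroxy-4-[(4-hydroxy-2-methoxy-3,6-dimethylbenzoyl)oxy]-3,5,6-trimethylbenzoate
Product: 19 methyl 4-[(5-chloro-4-hydroxy-2-methoxy-3,6-dimethylbenzoyl)oxy]-2-hydroxy-3,5,6-trimethylbenzoate (target)
Conditions: NCS (1.0 equiv), MeCN, 0 °C to rt
Reagents that add atoms: N-chlorosuccinimide, O=C1CCC(=O)N1Cl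
Why: Electrophilic aromatic chlorination has a single site for substitution, C5'–H, which is ortho to the 4'-OH and para to the 2'-OMe, whereas ring B is fully substituted and less electron-rich.

Compound list
1 | 2,2,6-trimethyl-4H-1,3-dioxin-4-one | CC1=CC(=O)OC(C)(C)O1 | starting material
2 | 6-ethyl-2,2-dimethyl-4H-1,3-dioxin-4-one | CCC1=CC(=O)OC(C)(C)O1 | intermediate
3 | acetyl chloride | CC(=O)Cl | starting material
4 | 2,2-dimethyl-6-(3-oxobutan-2-yl)-4H-1,3-dioxin-4-one (racemic) | CC(=O)C(C)C1=CC(=O)OC(C)(C)O1 | intermediate
5 | N-methoxy-N-methylacetamide | CON(C)C(C)=O | starting material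
6 | 2,2-dimethyl-6-(3,5-dioxohexan-2-yl)-4H-1,3-dioxin-4-one (racemic) | CC(=O)CC(=O)C(C)C1=CC(=O)OC(C)(C)O1 | intermediate
7 | atraric acid, methyl 2,4-dihydroxy-3,6-dimethylbenzoate | COC(=O)c1c(C)cc(O)c(C)c1O | starting material
8 | methyl 5-formyl-2,4-dihydroxy-3,6-dimethylbenzoate | COC(=O)c1c(C)c(C=O)c(O)c(C)c1O | intermediate
9 | methyl 2,4-dihydroxy-3,5,6-trimethylbenzoate | COC(=O)c1c(C)c(C)c(O)c(C)c1O | intermediate
10 | methyl 4-(allyloxy)-2-hydroxy-3,5,6-trimethylbenzoate | COC(=O)c1c(C)c(C)c(OCC=C)c(C)c1O | intermediate
11 | methyl 4-(allyloxy)-2-(benzyloxy)-3,5,6-trimethylbenzoate | COC(=O)c1c(C)c(C)c(OCC=C)c(C)c1OCc1ccccc1 | intermediate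
12 | methyl 2-(benzyloxy)-4-hydroxy-3,5,6-trimethylbenzoate | COC(=O)c1c(C)c(C)c(O)c(C)c1OCc1ccccc1 | intermediate
13 | acylketene, 4-methyl-3,5,7-trioxooct-1-en-1-one (not isolated) | CC(=O)CC(=O)C(C)C(=O)C=C=O | intermediate
14 | aryl triketo ester, 3-(benzyloxy)-4-(methoxycarbonyl)-2,5,6-trimethylphenyl 4-methyl-3,5,7-trioxooctanoate (not isolated) | CC(=O)CC(=O)C(C)C(=O)CC(=O)Oc1c(C)c(C)c(C(=O)OC)c(OCc2ccccc2)c1C | intermediate
15 | methyl 2-(benzyloxy)-4-[(2,4-dihydroxy-3,6-dimethylbenzoyl)oxy]-3,5,6-trimethylbenzoate | COC(=O)c1c(C)c(C)c(OC(=O)c2c(C)cc(O)c(C)c2O)c(C)c1OCc1ccccc1 | intermediate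
16 | methyl 2-(benzyloxy)-4-{[4-(benzyloxy)-2-hydroxy-3,6-dimethylbenzoyl]oxy}-3,5,6-trimethylbenzoate | COC(=O)c1c(C)c(C)c(OC(=O)c2c(C)cc(OCc3ccccc3)c(C)c2O)c(C)c1OCc1ccccc1 | intermediate
17 | methyl 2-(benzyloxy)-4-{[4-(benzyloxy)-2-methoxy-3,6-dimethylbenzoyl]oxy}-3,5,6-trimethylbenzoate | COC(=O)c1c(C)c(C)c(OC(=O)c2c(C)cc(OCc3ccccc3)c(C)c2OC)c(C)c1OCc1ccccc1 | intermediate
18 | methyl 2-hydroxy-4-[(4-hydroxy-2-methoxy-3,6-dimethylbenzoyl)oxy]-3,5,6-trimethylbenzoate | COC(=O)c1c(C)c(C)c(OC(=O)c2c(C)cc(O)c(C)c2OC)c(C)c1O | intermediate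
19 | methyl 4-[(5-chloro-4-hydroxy-2-methoxy-3,6-dimethylbenzoyl)oxy]-2-hydroxy-3,5,6-trimethylbenzoate | COC(=O)c1c(C)c(C)c(OC(=O)c2c(C)c(Cl)c(O)c(C)c2OC)c(C)c1O | target

Total step count: 13.
Longest linear sequence: 10 steps (7 to 19, steps 4–13). The dioxinone branch (steps 1–3) joins at step 9.

Steps most likely to fail

1. Step 9.
- What may go wrong: the ketene may close on its own C4' enol oxygen faster than the hindered, weakly nucleophilic phenol adds. The aryl ester may also lose its aryloxide during the amine treatment.
- Fallback (preformed ring A and classical depside esterification): it sets out from 7, with 12 as partner, and comes back to the route at 17.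
- Atraric acid already holds the ring A carbon pattern. BnBr and K2CO3 in acetone should give methyl 4-(benzyloxy)-2-hydroxy-3,6-dimethylbenzoate F1.
- MeI and K2CO3 in DMF should then give methyl 4-(benzyloxy)-2-methoxy-3,6-dimethylbenzoate F2.
- KOH in aqueous DMSO at 100 °C should saponify the hindered ester to 4-(benzyloxy)-2-methoxy-3,6-dimethylbenzoic acid F3.
- F3 and 12 are then condensed with trifluoroacetic anhydride in toluene at room temperature. The electron-rich, di-ortho-substituted acid reacts through its mixed anhydride and acylium ion, which should give 17.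

2. Step 3.
- What may go wrong: the second deprotonation may be incomplete, a proton may pass from the acetamide to the dianion, and the product may aromatise early under base during the quench.
- Fallback (aldol addition followed by oxidation in place of acylation): it sets out from 4 and comes back at 6.
- The doubly deprotonated 4 is treated at −78 °C with acetaldehyde, a far faster electrophile that gives a non-acidic aldolate. This should lead to 6-(5-hydroxy-3-oxohexan-2-yl)-2,2-dimethyl-4H-1,3-dioxin-4-one F4 as a diastereomer mixture of no consequence.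
- Oxidation with Dess–Martin periodinane in CH2Cl2 should then give 6 under neutral conditions.

3. Step 2.
- What may go wrong: the more hindered secondary nucleophile may undergo O-acylation or alpha-acylation, and proton exchange may limit conversion.
- Fallback (the two C–C bonds made in reverse order): it sets out from 1 and comes back at 4.
- Compound 1 is deprotonated with LiN(SiMe3)2 and acetylated with 3 at its unbranched gamma carbon. This should give 2,2-dimethyl-6-(2-oxopropyl)-4H-1,3-dioxin-4-one F5.
- The doubly activated CH2 group of F5 is then monomethylated as a soft enolate with K2CO3 and MeI (1 equiv) in acetone to give 4.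

Further compounds
F1 | step 9 | methyl 4-(benzyloxy)-2-hydroxy-3,6-dimethylbenzoate | COC(=O)c1c(C)cc(OCc2ccccc2)c(C)c1O
F2 | step 9 | methyl 4-(benzyloxy)-2-methoxy-3,6-dimethylbenzoate | COC(=O)c1c(C)cc(OCc2ccccc2)c(C)c1OC
F3 | step 9 | 4-(benzyloxy)-2-methoxy-3,6-dimethylbenzoic acid | OC(=O)c1c(C)cc(OCc2ccccc2)c(C)c1OC
F4 | step 3 | 6-(5-hydroxy-3-oxohexan-2-yl)-2,2-dimethyl-4H-1,3-dioxin-4-one (diastereomer mixture) | CC(O)CC(=O)C(C)C1=CC(=O)OC(C)(C)O1
F5 | step 2 | 2,2-dimethyl-6-(2-oxopropyl)-4H-1,3-dioxin-4-one | CC(=O)CC1=CC(=O)OC(C)(C)O1
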